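Remark on the chemistry: (S)-4-benzyl-1,3-oxazolidin-2-one is taken as a commercial chiral auxiliary, and all three phenols are carried as tert-butyldimethylsilyl (TBS) ethers so that one buffered desilylation ends the synthesis. In names, Ar = 4-[(tert-butyldimethylsilyl)oxy]-3-methoxyphenyl. Ring A is numbered O1, C2 (aryl), C3 (bearing the ester methylene C6), C4 (bearing the carbinol carbon C7), C5 (CH2).

## Analysis of the target

The target 28 is a tetrahydrofuran lignan whose primary alcohol is esterified with p-coumaric acid. It has one ring (ring A) and four contiguous stereocentres: C2 (S), C3 (R), C4 (R) and the exocyclic carbinol C7 (S). The aryl group on C2 is trans to C6 on C3, whereas C6 and C7 are cis on C3 and C4, which is the less stable arrangement on a five-membered ring. Sensitive groups are the three free phenols, the (E)-cinnamate ester (base-labile, a conjugate acceptor, not compatible with hydrogenation) and two benzylic C–O bonds para to oxygen donors (C2–O1 and C7–OH), which ionise easily under acid. A free 1,4-diol at C6 and C7 would close to a furofuran, so the two oxygens must never be free together under acidic conditions. The difficulties are therefore the 3,4-cis relation, the exocyclic centre C7, and the differentiation of the acylated primary oxygen on C6 from the free secondary oxygen on C7. The plan rests on two features: C5 is an unsubstituted methylene flanked only by O1 and C4, so it can enter as the methyl group of a methyl ether on O1; and C6 and C7 are cis, so they can be tied into a γ-lactone (C7 as carbonyl carbon, C6 as alkoxy carbon) that acts as tether for the ring closure and later offers C7 as an electrophile while freeing only the C6 hydroxyl.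

## Retrosynthetic reasoning

28 from 27. The three phenols are masked as silyl ethers in 27, because free phenols would quench the organolithium step and compete in the acylation. One buffered desilylation at the end is all that is needed.

27 from 26. The C7–H bond is cut, so C7 is a ketone in 26. Keeping C7 at the ketone level until after the esterification means that a free C6/C7 diol never exists. The forward reduction has to deliver the 7S alcohol next to the C4 centre without touching the cinnamate.

26 from 22 and 25. The ester C–O bond is cut. Hydroxy ketone 22 has a single free hydroxyl, so acylation with the silylated acid 25 needs no selectivity between alcohols.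

22 from 17 and 19. The bond between C7 and its aryl ring is cut. Lactone 17 is the acyl donor: the aryllithium 20 made from bromide 19 adds to the C7 carbonyl through lactolate 21, and the ring opening frees exactly the C6 hydroxyl. The forward step must stop after one addition.

17 from 16 (key disconnection). The C4–C5 bond is cut, turning C5 back into the methyl group of the ether on O1 and C4 into a diazo-bearing carbenoid precursor. This cut is preferred over C2–C3 or O1–C2 because C5 has no substituent. Only one stereocentre (C4) is created, and its configuration is dictated by the cis fusion of the bicycle; C2 and C3 are already in place. The forward reaction must be a chemoselective 1,5 C–H insertion into a methyl ether.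

16 from 14, 14 from 13, 13 from 11. The diazo group comes from diazo transfer onto lactone 14 by way of the trifluoroacetyl lactone 15. The lactone carbonyl C7 is traced to the internal carbon of a terminal alkene: oxidative cleavage of 11 gives hydroxy aldehyde 12, which closes to lactol 13 and is oxidised. C6 is the primary alcohol carbon of 11.

11 from 10, 10 from 9. The primary alcohol comes from reductive removal of the auxiliary from 10. The methyl ether (the future C5) comes from O-methylation of aldol adduct 9, which must not trigger retro-aldol cleavage.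

9 from 6 and 2. The C2–C3 bond is cut as a syn aldol between the boron enolate 7 of imide 6 and aldehyde 2, passing through boron aldolate 8. This one step sets C2 and C3 in the absolute sense required, and the allyl group of 6 carries C4 and C7.

6 from 3 and 4 (through mixed anhydride 5); 2 from 1; 19 from 18; 25 from 23 (through 24). These are protecting-group and acylation operations on commercial materials.

## Alternatives that were turned down

Alternative 1: Ring A is cut at O1–C2 and C3–C4, and the lactone at its C6–O bond, giving the cis epoxy alcohol A1 and the arylidene malonate A2. In the forward sense the potassium alkoxide of A1 adds to A2, the malonate anion opens the oxirane at C4 (5-exo-tet, inversion), and the alkoxide released at C7 lactonises onto the cis ester to give A3.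
- For: three bonds, two rings and both aryl groups arrive in one flask from two fragments of similar size. C4 and C7 are copied from the epoxide. The route would be shorter and more convergent than the chosen one, and on these points it is stronger.
- Against: the oxirane carries an electron-rich aryl group on C7, so opening at the benzylic carbon (6-endo) and Payne rearrangement of the epoxy alkoxide compete with the wanted 5-exo opening. The Z-allylic alcohol behind A1 belongs to a weak substrate class for asymmetric epoxidation. A3 carries a surplus ester on C3 that has to be removed by hot dealkoxycarbonylation.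
- Decisive drawback: the lactone of A3 has the C7 oxygen in the ring, so its reduction liberates the C6 and C7 hydroxyls together. That requires a selective acylation and exposes an acid-sensitive 1,4-diol.
- Comparison: the chosen route is longer, but its lactone is turned the other way, so only the C6 hydroxyl is ever free and each stereocentre is set in a step with one clear control element.

Alternative 2: Both halves are cut at the benzylic C–H bonds (C2–H and C7–H) and at the two lactone C–O bonds, leading to the epimerising diaroylsuccinate A4. In the forward sense RuCl(p-cymene)[(S,S)-TsDPEN] with formic acid and triethylamine reduces both ketones under dynamic kinetic resolution and each alkoxide lactonises onto the ester of the other half, giving the twofold-symmetric bis-lactone A5.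
- For: A4 is two or three steps from a vanillic acid derivative, one catalyst sets four stereocentres, and the symmetry raises the enantiomeric purity. To the bicyclic core this is clearly the shortest approach.
- Against: the target is not symmetric. One lactone carbonyl of A5 (C5) must be taken down to a methylene while keeping the ring, which means lactol formation and ionic deoxygenation on a scaffold holding two benzylic C–O bonds para to silyloxy groups. The other lactone must be reduced to the C6/C7 diol, which again needs selective acylation. The double reduction also has to control the relative configuration of two epimerisable centres through two successive events, the second on a changed substrate.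
- Comparison: the chosen route never has to separate two equal functional groups, because C5, C6 and C7 sit at three different oxidation levels from the start.

Alternative 3: Ring A is cut at C2–C3 and C4–C5. Fluoride converts the α-chloro silylmethyl ether A6 into the non-stabilised carbonyl ylide A7, which adds across the double bond of the (S)-5-aryl butenolide A8 to give cycloadduct A9.
- For: two C–C bonds and ring A form in one step from two halves. The C7 centre of A8 can direct the facial approach. The sequence is short.
- Against: the ylide is unsymmetrical, and its benzylic terminus must bond to the α-carbon of the butenolide, which is not the electronically obvious orientation. The exo or endo placement of the aryl group on C2 is open as well. The γ-hydrogen of A8 is benzylic and vinylogously acidic, so the fluoride conditions threaten its configuration. A6, an α-chloro ether of an electron-rich benzaldehyde, is very labile. The lactone of A9 is again turned with C7–O in the ring, so the diol problem returns.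
- Comparison: this route is more convergent, but regio-, diastereo- and facial selectivity all rest on one step. The chosen route takes C2 and C3 from an auxiliary-controlled aldol and C4 from a tether.

Key step: step 9

## Route

Step 1
Reactants: 1 vanillin
Product: 2 4-[(tert-butyldimethylsilyl)oxy]-3-methoxybenzaldehyde
Conditions: TBSCl, imidazole, CH2Cl2, rt
Reagents that add atoms: tert-butyldimethylsilyl chloride, CC(C)(C)[Si](C)(C)Cl
Why: Standard silylation of a phenol; the aldehyde is untouched and the silyl ether tolerates the boron aldol, hydride and carbenoid steps that follow.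

Step 2
Reactants: 3 pent-4-enoic acid; 4 (S)-4-benzyl-1,3-oxazolidin-2-one
Product: 6 (4S)-4-benzyl-3-(pent-4-enoyl)-1,3-oxazolidin-2-one, via pent-4-enoic pivalic anhydride 5 (not isolated)
Conditions: t-BuCOCl, Et3N, THF, −20 °C; then LiCl, 4, −20 °C to rt
Reagents that add atoms: none
Why: Mixed-anhydride N-acylation of the oxazolidinone; the hindered pivaloyl carbonyl directs attack to the pentenoyl carbonyl and LiCl activates the auxiliary under mild base.

Step 3
Reactants: 6 (4S)-4-benzyl-3-(pent-4-enoyl)-1,3-oxazolidin-2-one; 2 4-[(tert-butyldimethylsilyl)oxy]-3-methoxybenzaldehyde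
Product: 9 (4S)-4-benzyl-3-{(2S)-2-[(S)-Ar(hydroxy)methyl]pent-4-enoyl}-1,3-oxazolidin-2-one, via dibutylboron (Z)-enolate 7 (not isolated), via dibutylboron aldolate 8 (not isolated)
Conditions: Bu2BOTf, i-Pr2NEt, CH2Cl2, 0 °C; 2, −78 to 0 °C; then pH 7 buffer, MeOH, 30% H2O2, 0 °C
Reagents that add atoms: none
Why: Evans syn aldol: soft enolisation gives the (Z)-boron enolate, which reacts through a closed chair (Zimmerman–Traxler) transition state on the face away from the benzyl group of the auxiliary, setting C3 and C2 together as the syn (2S, carbinol S) adduct expected from the (S)-auxiliary with an aryl aldehyde.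

Step 4
Reactants: 9 (4S)-4-benzyl-3-{(2S)-2-[(S)-Ar(hydroxy)methyl]pent-4-enoyl}-1,3-oxazolidin-2-one
Product: 10 (4S)-4-benzyl-3-{(2S)-2-[(S)-Ar(methoxy)methyl]pent-4-enoyl}-1,3-oxazolidin-2-one
Conditions: Me3OBF4, 1,8-bis(dimethylamino)naphthalene, 4 Å MS, CH2Cl2, 0 °C to rt
Reagents that add atoms: trimethyloxonium tetrafluoroborate, C[O+](C)C.F[B-](F)(F)F
Why: O-alkylation with a Meerwein salt and a non-nucleophilic proton scavenger methylates the neutral alcohol without forming an alkoxide, so retro-aldol cleavage and epimerisation at C3 are avoided; the methyl carbon introduced here becomes C5.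

Step 5
Reactants: 10 (4S)-4-benzyl-3-{(2S)-2-[(S)-Ar(methoxy)methyl]pent-4-enoyl}-1,3-oxazolidin-2-one
Product: 11 (2R)-2-[(S)-Ar(methoxy)methyl]pent-4-en-1-ol
Conditions: LiBH4, MeOH (1 equiv), THF, 0 °C
Reagents that add atoms: none
Why: Reductive cleavage of the N-acyl oxazolidinone at the exocyclic carbonyl gives the primary alcohol (the future C6–OH) and returns the auxiliary; aryl silyl ether, methyl ether and alkene are inert to LiBH4.

Step 6
Reactants: 11 (2R)-2-[(S)-Ar(methoxy)methyl]pent-4-en-1-ol
Product: 13 (4R)-4-[(S)-Ar(methoxy)methyl]oxolan-2-ol (both anomers), via (3R,4S)-4-Ar-3-(hydroxymethyl)-4-methoxybutanal 12 (not isolated)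
Conditions: OsO4 (cat.), NaIO4, 2,6-lutidine, 1,4-dioxane/H2O (3:1), rt
Reagents that add atoms: osmium tetroxide, O=[Os](=O)(=O)=O (delivers the new oxygen); sodium periodate, [Na+].[O-]I(=O)(=O)=O (terminal oxidant that restores the oxygen on osmium)
Why: Lemieux–Johnson cleavage of the terminal alkene is chosen over ozonolysis because it leaves the electron-rich arene alone; the γ-hydroxy aldehyde closes spontaneously to the five-membered lactol.

Step 7
Reactants: 13 (4R)-4-[(S)-Ar(methoxy)methyl]oxolan-2-ol
Product: 14 (4R)-4-[(S)-Ar(methoxy)methyl]oxolan-2-one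
Conditions: (n-Pr4N)RuO4 (cat.), N-methylmorpholine N-oxide, 4 Å MS, CH2Cl2, rt
Reagents that add atoms: none
Why: Ley–Griffith oxidation of a lactol to the γ-lactone under neutral conditions; the benzylic methyl ether and the silyl ether are not oxidised.

Step 8
Reactants: 14 (4R)-4-[(S)-Ar(methoxy)methyl]oxolan-2-one
Product: 16 (4R)-3-diazo-4-[(S)-Ar(methoxy)methyl]oxolan-2-one, via (4R)-4-[(S)-Ar(methoxy)methyl]-3-(trifluoroacetyl)oxolan-2-one 15 (not isolated)
Conditions: LiN(SiMe3)2, THF, −78 °C; CF3CO2CH2CF3; then MeSO2N3, Et3N, H2O (1 equiv), MeCN, rt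
Reagents that add atoms: methanesulfonyl azide, CS(=O)(=O)N=[N+]=[N-]
Why: Deacylative Regitz diazo transfer: Claisen-type trifluoroacetylation of the lactone enolate activates the α-carbon, and the sulfonyl azide then transfers N2 while the trifluoroacetyl group leaves as the acyl sulfonamide; the enolate has no β-leaving group, so C3 and C2 are not endangered.

Step 9
Reactants: 16 (4R)-3-diazo-4-[(S)-Ar(methoxy)methyl]oxolan-2-one
Product: 17 (3aR,4S,6aR)-4-Ar-tetrahydro-1H,3H-furo[3,4-c]furan-1-one (exo-2-aryl-3,7-dioxabicyclo[3.3.0]octan-6-one)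
Conditions: Rh2(acam)4 (dirhodium tetraacetamidate, Rh2(NHCOCH3)4, 2 mol%), CH2Cl2, reflux, slow addition of 16 at high dilution
Reagents that add atoms: none
Why: Rh2(acam)4 takes up the diazo carbon of 16 and loses N2 to give an electrophilic rhodium carbenoid at C4, which engages a C–H bond of the O1 methyl group in a concerted three-centre transition state; the positive charge building at C5 is stabilised by the lone pair of O1, and the catalyst is released as the C4–C5 and C4–H bonds form. The closest known reaction type is the dirhodium-catalysed 1,5 C–H insertion of α-diazo lactones and esters next to an ether oxygen to give tetrahydrofurans, which includes insertion into O-methyl groups and the closure of benzyl ethers onto diazo lactones to give 3,7-dioxabicyclo[3.3.0]octanones. Ring A closes as a five-membered ring by 1,5 insertion (C4, C3, C2, O1, C5); the benzylic C2–H is only 1,3 to the carbenoid and would give a cyclopropane. The one new stereocentre, C4, is controlled by the lactone tether, since a bicyclo[3.3.0] system can only be cis-fused; C6 and C7 therefore end up cis as in the target, C2 and C3 are untouched, and C5 is not stereogenic. The selectivity needed is chemoselectivity: insertion must outrun 1,2-hydride migration from C3, attack on the electron-rich arene (its ortho C–H is also 1,5 to the carbenoid) and carbene dimerisation. The acetamidate ligands make the carbenoid less electrophilic and more selective, which favours aliphatic insertion over arene attack and hydride migration; the ether oxygen activates the methyl C–H bonds; slow addition at high dilution suppresses dimerisation.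

Step 10
Reactants: 18 4-bromo-2-methoxyphenol
Product: 19 (4-bromo-2-methoxyphenoxy)(tert-butyl)dimethylsilane
Conditions: TBSCl, imidazole, DMF, rt
Reagents that add atoms: tert-butyldimethylsilyl chloride, CC(C)(C)[Si](C)(C)Cl
Why: Phenol silylation; the silyloxy group is para to bromine, so the derived aryllithium cannot undergo an ortho silyl migration.

Step 11
Reactants: 17 (3aR,4S,6aR)-4-Ar-tetrahydro-1H,3H-furo[3,4-c]furan-1-one; 19 (4-bromo-2-methoxyphenoxy)(tert-butyl)dimethylsilane
Product: 22 [(2S,3R,4R)-2-Ar-3-(hydroxymethyl)oxolan-4-yl](Ar)methanone (ring A numbering), via aryllithium ArLi 20 (not isolated), via lithium lactolate 21 (not isolated)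
Conditions: 19, n-BuLi, THF, −78 °C; then added slowly to 17, THF, −78 °C; aq. NH4Cl at −78 °C
Reagents that add atoms: none
Why: Bromine–lithium exchange followed by 1,2-addition of the aryllithium to the lactone carbonyl; the tetrahedral lithium lactolate persists at −78 °C, so a second addition is held back, and quenching releases the aryl ketone at C7 together with the free C6 hydroxyl.

Step 12
Reactants: 23 p-coumaric acid
Product: 25 (E)-3-{4-[(tert-butyldimethylsilyl)oxy]phenyl}prop-2-enoic acid, via tert-butyldimethylsilyl (E)-3-{4-[(tert-butyldimethylsilyl)oxy]phenyl}prop-2-enoate 24 (not isolated)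
Conditions: TBSCl (2.2 equiv), imidazole, DMF, rt; then AcOH/THF/H2O, rt
Reagents that add atoms: tert-butyldimethylsilyl chloride, CC(C)(C)[Si](C)(C)Cl
Why: Exhaustive silylation followed by selective hydrolysis of the much more labile silyl ester under mild acid, which leaves the aryl silyl ether in place.

Step 13
Reactants: 22 [(2S,3R,4R)-2-Ar-3-(hydroxymethyl)oxolan-4-yl](Ar)methanone; 25 (E)-3-{4-[(tert-butyldimethylsilyl)oxy]phenyl}prop-2-enoic acid
Product: 26 [(2S,3R,4R)-2-Ar-4-(Ar-carbonyl)oxolan-3-yl]methyl (E)-3-{4-[(tert-butyldimethylsilyl)oxy]phenyl}prop-2-enoate (ring A numbering)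
Conditions: EDC·HCl, DMAP (cat.), CH2Cl2, 0 °C to rt
Reagents that add atoms: none
Why: Steglich-type carbodiimide esterification of the only free hydroxyl; the open hydroxy ketone is drained from its equilibrium with the cyclic hemiketal, and the weakly basic medium should not epimerise C4.

Step 14
Reactants: 26 [(2S,3R,4R)-2-Ar-4-(Ar-carbonyl)oxolan-3-yl]methyl (E)-3-{4-[(tert-butyldimethylsilyl)oxy]phenyl}prop-2-enoate
Product: 27 [(2S,3R,4R)-2-Ar-4-[(S)-Ar(hydroxy)methyl]oxolan-3-yl]methyl (E)-3-{4-[(tert-butyldimethylsilyl)oxy]phenyl}prop-2-enoate (ring A numbering)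
Conditions: 2-methyl-CBS-oxazaborolidine (20 mol%, the enantiomer that furnishes the 7S alcohol), catecholborane, toluene, −78 to −40 °C
Reagents that add atoms: none
Why: Corey–Bakshi–Shibata reduction: with the aryl group as the large substituent, the selected enantiomer of the catalyst delivers hydride to the face that gives the (S)-carbinol at C7. A Felkin–Anh analysis of the C4 centre (C3 anti to the incoming hydride, C5 beside the carbonyl oxygen) predicts the same sense, so catalyst and substrate should reinforce each other; catecholborane at low temperature should not touch the cinnamate.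

Step 15
Reactants: 27 [(2S,3R,4R)-2-Ar-4-[(S)-Ar(hydroxy)methyl]oxolan-3-yl]methyl (E)-3-{4-[(tert-butyldimethylsilyl)oxy]phenyl}prop-2-enoate
Product: 28 [(2S,3R,4R)-4-[(S)-hydroxy(4-hydroxy-3-methoxyphenyl)methyl]-2-(4-hydroxy-3-methoxyphenyl)oxolan-3-yl]methyl (E)-3-(4-hydroxyphenyl)prop-2-enoate (target, CNP0330050.2)
Conditions: Bu4NF, AcOH (1:1), THF, 0 °C
Reagents that add atoms: none
Why: Fluoride cleaves the three aryl silyl ethers; buffering with acetic acid keeps the phenols protonated, so the cinnamate ester and the benzylic alcohol should survive and no stereocentre is touched.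

## Compound list

1 | vanillin | COc1cc(C=O)ccc1O | starting material
2 | 4-[(tert-butyldimethylsilyl)oxy]-3-methoxybenzaldehyde | COc1cc(C=O)ccc1O[Si](C)(C)C(C)(C)C | intermediate
3 | pent-4-enoic acid | C=CCCC(=O)O | starting material
4 | (S)-4-benzyl-1,3-oxazolidin-2-one | O=C1OC[C@H](Cc2ccccc2)N1 | starting material
5 | pent-4-enoic pivalic anhydride (not isolated) | C=CCCC(=O)OC(=O)C(C)(C)C | intermediate
6 | (4S)-4-benzyl-3-(pent-4-enoyl)-1,3-oxazolidin-2-one | C=CCCC(=O)N1[C@@H](Cc2ccccc2)COC1=O | intermediate
7 | dibutylboron (Z)-enolate of 6 (not isolated) | CCCCB(CCCC)O/C(=C\CC=C)N1[C@@H](Cc2ccccc2)COC1=O | intermediate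
8 | dibutylboron aldolate of 9 (not isolated) | CCCCB(CCCC)O[C@H](c1ccc(O[Si](C)(C)C(C)(C)C)c(OC)c1)[C@H](CC=C)C(=O)N1[C@@H](Cc2ccccc2)COC1=O | intermediate
9 | (4S)-4-benzyl-3-{(2S)-2-[(S)-Ar(hydroxy)methyl]pent-4-enoyl}-1,3-oxazolidin-2-one | O[C@H](c1ccc(O[Si](C)(C)C(C)(C)C)c(OC)c1)[C@H](CC=C)C(=O)N1[C@@H](Cc2ccccc2)COC1=O | intermediate
10 | (4S)-4-benzyl-3-{(2S)-2-[(S)-Ar(methoxy)methyl]pent-4-enoyl}-1,3-oxazolidin-2-one | CO[C@H](c1ccc(O[Si](C)(C)C(C)(C)C)c(OC)c1)[C@H](CC=C)C(=O)N1[C@@H](Cc2ccccc2)COC1=O | intermediate
11 | (2R)-2-[(S)-Ar(methoxy)methyl]pent-4-en-1-ol | CO[C@H](c1ccc(O[Si](C)(C)C(C)(C)C)c(OC)c1)[C@H](CC=C)CO | intermediate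
12 | (3R,4S)-4-Ar-3-(hydroxymethyl)-4-methoxybutanal (not isolated) | CO[C@H](c1ccc(O[Si](C)(C)C(C)(C)C)c(OC)c1)[C@H](CC=O)CO | intermediate
13 | (4R)-4-[(S)-Ar(methoxy)methyl]oxolan-2-ol (both anomers) | CO[C@H](c1ccc(O[Si](C)(C)C(C)(C)C)c(OC)c1)[C@H]1COC(O)C1 | intermediate
14 | (4R)-4-[(S)-Ar(methoxy)methyl]oxolan-2-one | CO[C@H](c1ccc(O[Si](C)(C)C(C)(C)C)c(OC)c1)[C@H]1COC(=O)C1 | intermediate
15 | (4R)-4-[(S)-Ar(methoxy)methyl]-3-(trifluoroacetyl)oxolan-2-one (not isolated) | CO[C@H](c1ccc(O[Si](C)(C)C(C)(C)C)c(OC)c1)[C@H]1COC(=O)C1C(=O)C(F)(F)F | intermediate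
16 | (4R)-3-diazo-4-[(S)-Ar(methoxy)methyl]oxolan-2-one | CO[C@H](c1ccc(O[Si](C)(C)C(C)(C)C)c(OC)c1)[C@H]1COC(=O)C1=[N+]=[N-] | intermediate
17 | (3aR,4S,6aR)-4-Ar-tetrahydro-1H,3H-furo[3,4-c]furan-1-one | O=C1[C@H]2CO[C@H](c3ccc(O[Si](C)(C)C(C)(C)C)c(OC)c3)[C@H]2CO1 | intermediate
18 | 4-bromo-2-methoxyphenol | COc1cc(Br)ccc1O | starting material
19 | (4-bromo-2-methoxyphenoxy)(tert-butyl)dimethylsilane | COc1cc(Br)ccc1O[Si](C)(C)C(C)(C)C | intermediate
20 | {4-[(tert-butyldimethylsilyl)oxy]-3-methoxyphenyl}lithium (not isolated) | [Li]c1ccc(O[Si](C)(C)C(C)(C)C)c(OC)c1 | intermediate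
21 | lithium lactolate from 17 and 20, hemiketal carbon undefined (not isolated) | [Li]OC1(c3ccc(O[Si](C)(C)C(C)(C)C)c(OC)c3)[C@H]2CO[C@H](c3ccc(O[Si](C)(C)C(C)(C)C)c(OC)c3)[C@H]2CO1 | intermediate
22 | [(2S,3R,4R)-2-Ar-3-(hydroxymethyl)oxolan-4-yl](Ar)methanone | COc1cc(C(=O)[C@H]2CO[C@H](c3ccc(O[Si](C)(C)C(C)(C)C)c(OC)c3)[C@H]2CO)ccc1O[Si](C)(C)C(C)(C)C | intermediate
23 | p-coumaric acid | OC(=O)/C=C/c1ccc(O)cc1 | starting material
24 | tert-butyldimethylsilyl (E)-3-{4-[(tert-butyldimethylsilyl)oxy]phenyl}prop-2-enoate (not isolated) | CC(C)(C)[Si](C)(C)OC(=O)/C=C/c1ccc(O[Si](C)(C)C(C)(C)C)cc1 | intermediate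
25 | (E)-3-{4-[(tert-butyldimethylsilyl)oxy]phenyl}prop-2-enoic acid | OC(=O)/C=C/c1ccc(O[Si](C)(C)C(C)(C)C)cc1 | intermediate
26 | [(2S,3R,4R)-2-Ar-4-(Ar-carbonyl)oxolan-3-yl]methyl (E)-3-{4-[(tert-butyldimethylsilyl)oxy]phenyl}prop-2-enoate | COc1cc(C(=O)[C@H]2CO[C@H](c3ccc(O[Si](C)(C)C(C)(C)C)c(OC)c3)[C@H]2COC(=O)/C=C/c2ccc(O[Si](C)(C)C(C)(C)C)cc2)ccc1O[Si](C)(C)C(C)(C)C | intermediate
27 | [(2S,3R,4R)-2-Ar-4-[(S)-Ar(hydroxy)methyl]oxolan-3-yl]methyl (E)-3-{4-[(tert-butyldimethylsilyl)oxy]phenyl}prop-2-enoate | COc1cc([C@@H](O)[C@H]2CO[C@H](c3ccc(O[Si](C)(C)C(C)(C)C)c(OC)c3)[C@H]2COC(=O)/C=C/c2ccc(O[Si](C)(C)C(C)(C)C)cc2)ccc1O[Si](C)(C)C(C)(C)C | intermediate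
28 | [(2S,3R,4R)-4-[(S)-hydroxy(4-hydroxy-3-methoxyphenyl)methyl]-2-(4-hydroxy-3-methoxyphenyl)oxolan-3-yl]methyl (E)-3-(4-hydroxyphenyl)prop-2-enoate | COc1cc([C@@H](O)[C@H]2CO[C@H](c3ccc(O)c(OC)c3)[C@H]2COC(=O)/C=C/c2ccc(O)cc2)ccc1O | target

## Step count and risks

Total: 15 steps. Longest linear sequence: 12 steps (1, 3, 4, 5, 6, 7, 8, 9, 11, 13, 14, 15, from vanillin; the same length from pent-4-enoic acid through step 2).

Least certain steps:

Step 9 (key step). The methyl C–H bonds are primary and the least reactive kind of ether C–H bond. The carbenoid may therefore be lost by 1,2-hydride migration from C3 or by electrophilic attack on the electron-rich arene before insertion occurs. Fallback, from 14 back to 17, closing ring A at the benzylic C2–O1 bond instead of at C4–C5: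
- Deprotonation of 14 with LiN(i-Pr)2 at −78 °C and trapping with gaseous formaldehyde should give the trans hydroxymethyl lactone F1.
- Renewed deprotonation with two equivalents of base, then kinetic protonation of the dianion by a bulky phenol from the face away from the C3 substituent, should give the cis hydroxymethyl lactone F2.
- BF3·OEt2 in CH2Cl2 at low temperature then ionises the benzylic methyl ether, assisted by the para silyloxy group, and the C5 hydroxyl captures the cation with loss of methanol. Because this closure is reversible, the exo aryl arrangement of 17 should result, with C3 and C4 fixing the absolute configuration.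

Step 11. The lactolate may collapse before the quench, leading to a second aryl addition. The aryllithium may also act as a base at C4, which would start β-elimination of O1, and the liberated ketone may epimerise at C4 toward the more stable 3,4-trans arrangement. Fallback, from 17 back to 22, with an acyl donor that cannot add twice:
- Opening of 17 with MeNH(OMe)·HCl and AlMe3 should give the hydroxy Weinreb amide F6.
- Silylation with Et3SiCl and imidazole gives the triethylsilyl ether F7.
- Addition of aryllithium 20 at −78 °C gives the silyl-protected ketone F8 through the stable chelated adduct.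
- Pyridinium p-toluenesulfonate in methanol removes the triethylsilyl group and returns 22.

Step 14. The alkyl flank of the ketone is α-branched, which may erode the facial discrimination of the oxazaborolidine, and the substrate bias may not point the way the Felkin–Anh analysis suggests. Fallback, from 17 back to 27, building the C7 centre in the opposite order:
- Reduction of 17 with i-Bu2AlH at −78 °C gives the lactol F9.
- The aryl Grignard reagent F10 (from 19 and Mg) is added in excess to the open aldehyde form to give the diol F11. Because aryl now adds to an aldehyde instead of hydride to an aryl ketone, a substrate bias that defeats the catalyst in step 14 leads here to the 7S alcohol.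
- Selective acylation of the primary hydroxyl of F11 with 25 (EDC·HCl, DMAP, low temperature, no acid) gives 27.

Step 4. The hindered benzylic alcohol beside the imide may alkylate slowly, and retro-aldol cleavage or epimerisation at C3 may set in before conversion is complete. Fallback, from 9 back to 11, methylating after the imide is gone:
- LiBH4 reduction of 9 gives the diol F3.
- Et3SiCl and imidazole at −78 °C silylate the primary hydroxyl to give F4.
- NaH and MeI methylate the benzylic alkoxide, which no longer has a retro-aldol pathway, to give F5.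
- Pyridinium p-toluenesulfonate in methanol removes the triethylsilyl group to give 11.

Step 15. Three phenols are released next to a p-hydroxybenzylic alcohol and a cinnamate, so loss of the ester or ionisation at C7 under the fluoride conditions is possible. Fallback, from 26 to 28, with the order of the last two operations reversed:
- Bu4NF and AcOH on the more robust ketone 26 give the triphenol keto ester F12.
- Reduction of F12 with the oxazaborolidine, used as whichever enantiomer delivers the 7S configuration, and excess catecholborane (the phenols are held as borate esters until work-up) gives 28.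

## Further compounds

F1 | step 9 | (3S,4R)-3-(hydroxymethyl)-4-[(S)-Ar(methoxy)methyl]oxolan-2-one (trans) | CO[C@H](c1ccc(O[Si](C)(C)C(C)(C)C)c(OC)c1)[C@H]1COC(=O)[C@@H]1CO
F2 | step 9 | (3R,4R)-3-(hydroxymethyl)-4-[(S)-Ar(methoxy)methyl]oxolan-2-one (cis) | CO[C@H](c1ccc(O[Si](C)(C)C(C)(C)C)c(OC)c1)[C@H]1COC(=O)[C@H]1CO
F3 | step 4 | (1S,2R)-1-Ar-2-(prop-2-en-1-yl)propane-1,3-diol | O[C@H](c1ccc(O[Si](C)(C)C(C)(C)C)c(OC)c1)[C@H](CC=C)CO
F4 | step 4 | (1S,2R)-1-Ar-2-{[(triethylsilyl)oxy]methyl}pent-4-en-1-ol | O[C@H](c1ccc(O[Si](C)(C)C(C)(C)C)c(OC)c1)[C@H](CC=C)CO[Si](CC)(CC)CC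
F5 | step 4 | triethyl{[(2R)-2-[(S)-Ar(methoxy)methyl]pent-4-en-1-yl]oxy}silane | CO[C@H](c1ccc(O[Si](C)(C)C(C)(C)C)c(OC)c1)[C@H](CC=C)CO[Si](CC)(CC)CC
F6 | step 11 | (3R,4R,5S)-5-Ar-4-(hydroxymethyl)-N-methoxy-N-methyloxolane-3-carboxamide | CON(C)C(=O)[C@H]1CO[C@H](c2ccc(O[Si](C)(C)C(C)(C)C)c(OC)c2)[C@H]1CO
F7 | step 11 | (3R,4R,5S)-5-Ar-N-methoxy-N-methyl-4-{[(triethylsilyl)oxy]methyl}oxolane-3-carboxamide | CON(C)C(=O)[C@H]1CO[C@H](c2ccc(O[Si](C)(C)C(C)(C)C)c(OC)c2)[C@H]1CO[Si](CC)(CC)CC
F8 | step 11 | [(2S,3R,4R)-2-Ar-3-{[(triethylsilyl)oxy]methyl}oxolan-4-yl](Ar)methanone | COc1cc(C(=O)[C@H]2CO[C@H](c3ccc(O[Si](C)(C)C(C)(C)C)c(OC)c3)[C@H]2CO[Si](CC)(CC)CC)ccc1O[Si](C)(C)C(C)(C)C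
F9 | step 14 | (3aR,4S,6aR)-4-Ar-tetrahydro-1H,3H-furo[3,4-c]furan-1-ol (both anomers) | OC1[C@H]2CO[C@H](c3ccc(O[Si](C)(C)C(C)(C)C)c(OC)c3)[C@H]2CO1
F10 | step 14 | {4-[(tert-butyldimethylsilyl)oxy]-3-methoxyphenyl}magnesium bromide | Br[Mg]c1ccc(O[Si](C)(C)C(C)(C)C)c(OC)c1
F11 | step 14 | (S)-Ar[(2S,3R,4R)-2-Ar-3-(hydroxymethyl)oxolan-4-yl]methanol | COc1cc([C@@H](O)[C@H]2CO[C@H](c3ccc(O[Si](C)(C)C(C)(C)C)c(OC)c3)[C@H]2CO)ccc1O[Si](C)(C)C(C)(C)C
F12 | step 15 | [(2S,3R,4R)-4-(4-hydroxy-3-methoxybenzoyl)-2-(4-hydroxy-3-methoxyphenyl)oxolan-3-yl]methyl (E)-3-(4-hydroxyphenyl)prop-2-enoate | COc1cc(C(=O)[C@H]2CO[C@H](c3ccc(O)c(OC)c3)[C@H]2COC(=O)/C=C/c2ccc(O)cc2)ccc1O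
A1 | alternative 1 | [(2S,3R)-3-{3-methoxy-4-[(triisopropylsilyl)oxy]phenyl}oxiran-2-yl]methanol (cis epoxy alcohol) | COc1cc([C@H]2O[C@H]2CO)ccc1O[Si](C(C)C)(C(C)C)C(C)C
A2 | alternative 1 | dimethyl 2-({3-methoxy-4-[(triisopropylsilyl)oxy]phenyl}methylidene)propanedioate | COC(=O)C(=Cc1ccc(O[Si](C(C)C)(C(C)C)C(C)C)c(OC)c1)C(=O)OC
A3 | alternative 1 | diexo 2,6-diaryl-1-(methoxycarbonyl)-3,7-dioxabicyclo[3.3.0]octan-8-one, bis(triisopropylsilyl ether) | COc1cc([C@@H](O4)[C@H]2CO[C@H](c3ccc(O[Si](C(C)C)(C(C)C)C(C)C)c(OC)c3)[C@@]2(C(=O)OC)C4=O)ccc1O[Si](C(C)C)(C(C)C)C(C)C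
A4 | alternative 2 | dimethyl 2,3-bis{4-[(tert-butyldimethylsilyl)oxy]-3-methoxybenzoyl}butanedioate (epimerising mixture) | COC(=O)C(C(=O)c1ccc(O[Si](C)(C)C(C)(C)C)c(OC)c1)C(C(=O)OC)C(=O)c1ccc(O[Si](C)(C)C(C)(C)C)c(OC)c1
A5 | alternative 2 | diexo 2,6-diaryl-3,7-dioxabicyclo[3.3.0]octane-4,8-dione, bis(tert-butyldimethylsilyl ether) | COc1cc([C@@H](O4)[C@H]2C(=O)O[C@H](c3ccc(O[Si](C)(C)C(C)(C)C)c(OC)c3)[C@H]2C4=O)ccc1O[Si](C)(C)C(C)(C)C
A6 | alternative 3 | ({chloro[3-methoxy-4-(prop-2-en-1-yloxy)phenyl]methoxy}methyl)trimethylsilane | COc1cc(C(Cl)OC[Si](C)(C)C)ccc1OCC=C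
A7 | alternative 3 | carbonyl ylide from A6 | [CH2-][O+]=Cc1ccc(OCC=C)c(OC)c1
A8 | alternative 3 | (5S)-5-[3-methoxy-4-(prop-2-en-1-yloxy)phenyl]furan-2(5H)-one | COc1cc([C@H]2OC(=O)C=C2)ccc1OCC=C
A9 | alternative 3 | diexo 2,6-diaryl-3,7-dioxabicyclo[3.3.0]octan-8-one, bis(allyl ether) | COc1cc([C@@H](O4)[C@H]2CO[C@H](c3ccc(OCC=C)c(OC)c3)[C@H]2C4=O)ccc1OCC=C
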